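A neighbour flask takes 80 mM of starting material where this flask takes 20 mM, and I want one number that serves both before either is run.

    initiator → 2 initiating radical (k1 = 0.019 /min)
    starting material + initiating radical → chain carrier (k2 = 26000 /M/s)
    partner + chain carrier → product + initiating radical (k3 = 12000 /M/s)
    2 chain carrier → ended chains A (k4 = 6 × 10⁶ /M/s)
    2 initiating radical → ended chains B (k5 = 2.0 × 10⁶ /M/s)
    solid reagent ⇌ partner, rate k6*(cs6 - [partner]) while solid is left; crystals form when [partner] > cs6 (cs6 = 15 mM, k6 = 0.24 /min)
    crystals ⇌ product, rate k7*(cs7 - [product]) while solid is left; crystals form when [product] > cs7 (cs7 = 18 mM, k7 = 2.4 /min)

starting material 20 mM; solid reagent 50.0 mM; initiator 0.48 mM; time 8.0 min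

- a species is counted by the starting material in it: one ended chains A counts as two
- amounts and yields of product count crystals too
- where a step has two of a species, its rate is k times that concentration squared, and two are used at each turn
- given per volume of solution although it is solid: solid reagent, crystals
- at the start none of the solid reagent is in solution
- run time (flask): 8.0 min

- amount of product and crystals together at 8.0 min, in percent of the starting material charged
- concentration of partner in solution at 2.0 min, in percent of saturation
- the change that raises the amount of product and crystals together at 8.0 min, in percent of the starting material charged most ("none" if none brings more than 2 percentage points) (blue / red / violet / teal / none)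
- amount of product and crystals together at 8.0 min, in percent of the starting material charged, after blue

- blue: doubling the dissolution coefficient of step 6, all else as stated
- red: doubling the dissolution coefficient of step 7, all else as stated
- violet: doubling the solubility in step 7, all else as stated
- teal: doubling the solubility in step 6, all else as stated

**First instants.** In this flask, initiating radical meets starting material within 0.00192 s. Chain carrier, the resting state, levels off on a time of about 0.524 s, far sooner than the earlier asked time of 2.0 min. Its level balances initiation against ended chains A:

chain carrier = √(0.019 /min × 0.48 mM / 6 × 10⁶ /M/s) = 1.59 × 10⁻⁴ mM

g = 12000 /M/s × chain carrier = 0.115 /min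

I call g the drain, the fraction of dissolved partner turned into product each minute: a pseudo-first-order constant with no starting material in it.

**Middle.** Partner starts from nothing and follows

change of partner = 0.24 /min × (15 mM − partner) − g × partner

Dissolution is twice the drain, so partner climbs with time constant 2.82 min to a plateau of 10.2 mM, half the charge. At that plateau, with starting material at its charge, I reckon ended chains B to form at 1.83% of the rate of ended chains A, so I ignore them. At 2.0 min I reckon partner at 34.4% of saturation.

**End.** Product then grows, as a fraction of the charge, at 0.0582 /min, after a lag of 2.65 min:

y = f × (time − lag) = 31.1%

I hold initiator at its charge, since its half-life of 36 min exceeds the run. By the end g has a factor 0.927 on it, so my figure runs high. That figure is below the ceiling of 90.0% of the charge, so red and violet bring nothing. By 8.0 min step 6 delivers at most 144% of the charge, even into a solution kept empty, against a solid charge of 250%, so the solid reagent holds out in this flask. Teal doubles the plateau, and my choice is teal. Blue gives 43.9%.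

The forecast says 29.8%, 34.4%, teal and 41.6%, with its drain “falling slowly as initiator decays”. Its y is lower than mine.

The simulation gives 29.7%, 34.4%, teal with a gain of 27 percentage points against 12 points for blue, and 41.6%, so the forecast held. Crystals in this flask stand at 0% at the end, and red gains 0 points. For the neighbour with 80 mM of starting material, g and the plateau hold no starting material, so my reckoning spreads the same product over the larger charge: 7.84%. That neighbour gives 7.48%, with partner at 9.70 mM and 92% of its starting material left.

The rate constants are made up; what happens was integrated by code.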